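**Retrosynthetic overview**
- Target ⇒ oxidative unmasking of a 1,4‑dimethoxynaphthalene ⇒ saturated side chain from one global asymmetric hydrogenation of a polyene, which sets the four methyl‑bearing centres.
- Polyene ⇒ one‑carbon Wittig linchpin (Ph3P=CH2) joining a cyclopentane aldehyde to an ω‑bromo farnesyl arene.
- Cyclopentane aldehyde ⇒ alkynol (methylalumination/prenylation builds the tail) ⇒ bridged lactone ⇒ meso cis‑cyclopentane‑1,3‑dicarboxylic anhydride, desymmetrised by an oxazaborolidine‑catalysed reduction that sets both ring centres.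
- ω‑Bromide ⇒ SeO2 oxidation of the terminal (E)‑methyl of a farnesyl arene ⇒ aryl Grignard + (2E,6E)‑farnesyl bromide.
- Rings: no carbocycle is built (cyclopentane and naphthalene are bought); the lactone ring forms in step 1 and is opened in step 2; the quinone ring is unveiled last.

Assumption: 1, 7, 11 and 12 are catalogue compounds; in step 1 a trial run settles the choice of catalyst antipode; the antipode named for every other chiral catalyst is the one expected to give the drawn configuration, and its mirror image is taken if a first run shows the opposite sense.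

**Step 1**
Reactants: 1 cis‑cyclopentane‑1,3‑dicarboxylic anhydride (meso)
Product: 4 (1S,5R)‑3‑oxabicyclo[3.2.1]octan‑2‑one, via hemiacylal 2 (not isolated), via hydroxy acid 3 (not isolated)
Conditions: 2‑methyl‑CBS‑oxazaborolidine (10 mol %, whichever enantiomer leads to the 1S,5R lactone), catecholborane (1.2 equiv), toluene, −40 °C; then NaBH4, MeOH, 0 °C; then 2 M HCl, rt
Reagents that add atoms: none
Why: Proposed new method: an oxazaborolidine‑catalysed (CBS‑type) desymmetrising hydride transfer to a meso cyclic anhydride, in which catecholborane bound at the catalyst nitrogen delivers hydride through a six‑membered transition state to the carbonyl held on the ring boron; hydride can reach either carbonyl only from the face anti to the two‑carbon bridge while the catalyst fixes which oxygen lone pair is bound, so only one of the two enantiotopic C=O groups meets both demands and both ring stereocentres (C1 S, C5 R) are set at once; NaBH4 then takes the borate hemiacylal on to the hydroxy acid, which lactonises on acidification; the closest known reaction types are the CBS reduction of meso cyclic imides to hydroxy‑lactams and the NaBH4 reduction of cyclic anhydrides to lactones.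

**Step 2**
Reactants: 4 (1S,5R)‑3‑oxabicyclo[3.2.1]octan‑2‑one
Product: 6 [(1R,3S)‑3‑ethynylcyclopentyl]methanol, via lactol 5 (not isolated)
Conditions: iBu2AlH (1.1 equiv), CH2Cl2, −78 °C; then MeOH, K2CO3, dimethyl (1‑diazo‑2‑oxopropyl)phosphonate, −78 °C to rt
Reagents that add atoms: dimethyl (1‑diazo‑2‑oxopropyl)phosphonate, COP(=O)(OC)C(=[N+]=[N-])C(C)=O
Why: Half‑reduction of the lactone stops at the aluminium lactolate, whose open aldehyde form undergoes Seyferth–Gilbert homologation with the Ohira–Bestmann reagent under mild carbonate conditions; no stereocentre is formed and both ring centres are carried through.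

**Step 3**
Reactants: 6 [(1R,3S)‑3‑ethynylcyclopentyl]methanol; 7 1‑chloro‑3‑methylbut‑2‑ene (prenyl chloride)
Product: 9 [(1R,3S)‑3‑[(2E)‑6‑methylhepta‑2,5‑dien‑2‑yl]cyclopentyl]methanol, via alkenylalane 8 (not isolated)
Conditions: Me3Al (3 equiv), Cp2ZrCl2 (25 mol %), ClCH2CH2Cl, 0 °C to rt; then 7, Pd(PPh3)4 (5 mol %), THF, rt
Reagents that add atoms: trimethylaluminium, C[Al](C)C
Why: Negishi zirconium‑catalysed carboalumination adds methyl and aluminium syn across the terminal alkyne (methyl on the inner carbon, the hydroxyl riding along as its aluminium alkoxide), and palladium‑catalysed allylation of the alkenylalane at the primary carbon of prenyl chloride with retention gives the pure (E)‑trisubstituted olefin that later defines the side‑chain methyl centre.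

**Step 4**
Reactants: 9 [(1R,3S)‑3‑[(2E)‑6‑methylhepta‑2,5‑dien‑2‑yl]cyclopentyl]methanol
Product: 10 (1R,3S)‑3‑[(2E)‑6‑methylhepta‑2,5‑dien‑2‑yl]cyclopentane‑1‑carbaldehyde
Conditions: Dess–Martin periodinane, CH2Cl2, 0 °C to rt
Reagents that add atoms: none
Why: Dess–Martin oxidation of the primary alcohol is neutral and fast, so the α‑stereocentre and the skipped diene survive; the aldehyde is used at once.

**Step 5**
Reactants: 11 2‑bromo‑1,4‑dimethoxy‑3‑methylnaphthalene; 12 (2E,6E)‑1‑bromo‑3,7,11‑trimethyldodeca‑2,6,10‑triene (farnesyl bromide)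
Product: 14 1,4‑dimethoxy‑2‑methyl‑3‑[(2E,6E)‑3,7,11‑trimethyldodeca‑2,6,10‑trien‑1‑yl]naphthalene, via arylmagnesium bromide 13 (not isolated)
Conditions: Mg, THF, 40 °C; then 12, CuBr·SMe2 (5 mol %), −20 °C to rt
Reagents that add atoms: none
Why: Copper‑catalysed Grignard allylation takes place at the primary carbon of the allylic bromide (attack at the other end would build a quaternary centre), so the (2E,6E) geometry is kept, as in standard menaquinone syntheses.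

**Step 6**
Reactants: 14 1,4‑dimethoxy‑2‑methyl‑3‑[(2E,6E)‑3,7,11‑trimethyldodeca‑2,6,10‑trien‑1‑yl]naphthalene
Product: 15 (2E,6E,10E)‑12‑(1,4‑dimethoxy‑3‑methylnaphthalen‑2‑yl)‑2,6,10‑trimethyldodeca‑2,6,10‑trien‑1‑ol
Conditions: SeO2 (0.3 equiv), tBuOOH (2 equiv), salicylic acid (10 mol %), CH2Cl2, 0 °C to rt
Reagents that add atoms: selenium dioxide, O=[Se]=O; tert‑butyl hydroperoxide, CC(C)(C)OO
Why: Riley–Sharpless allylic oxidation (ene reaction, then [2,3]‑sigmatropic shift) picks the (E)‑methyl of the most accessible terminal trisubstituted olefin and returns the double bond with (E) geometry.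

**Step 7**
Reactants: 15 (2E,6E,10E)‑12‑(1,4‑dimethoxy‑3‑methylnaphthalen‑2‑yl)‑2,6,10‑trimethyldodeca‑2,6,10‑trien‑1‑ol
Product: 16 2‑[(2E,6E,10E)‑12‑bromo‑3,7,11‑trimethyldodeca‑2,6,10‑trien‑1‑yl]‑1,4‑dimethoxy‑3‑methylnaphthalene
Conditions: CBr4, PPh3, CH2Cl2, 0 °C
Reagents that add atoms: carbon tetrabromide, BrC(Br)(Br)Br
Why: The Appel reaction turns the primary allylic alcohol into the bromide by SN2 displacement without allylic shift or loss of olefin geometry.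

**Step 8**
Reactants: 16 2‑[(2E,6E,10E)‑12‑bromo‑3,7,11‑trimethyldodeca‑2,6,10‑trien‑1‑yl]‑1,4‑dimethoxy‑3‑methylnaphthalene; 10 (1R,3S)‑3‑[(2E)‑6‑methylhepta‑2,5‑dien‑2‑yl]cyclopentane‑1‑carbaldehyde
Product: 19 2‑[(2E,6E,10E,13Z)‑3,7,11‑trimethyl‑14‑[(1R,3S)‑3‑[(2E)‑6‑methylhepta‑2,5‑dien‑2‑yl]cyclopentyl]tetradeca‑2,6,10,13‑tetraen‑1‑yl]‑1,4‑dimethoxy‑3‑methylnaphthalene, via phosphonium bromide 17 (not isolated), via ylide 18 (not isolated)
Conditions: Ph3PCH3Br, KN(SiMe3)2, THF, −78 to 0 °C; then 16, −78 to 0 °C; then KN(SiMe3)2, −78 °C; then 10, −78 °C to rt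
Reagents that add atoms: methyltriphenylphosphonium bromide, C[P+](c1ccccc1)(c1ccccc1)c1ccccc1.[Br-]
Why: C‑alkylation of methylenetriphenylphosphorane by the primary allylic bromide (SN2) gives the one‑carbon‑longer phosphonium salt, whose ylide undergoes Wittig olefination with the aldehyde; the new disubstituted alkene (Z drawn) is saturated in step 9, and the cold salt‑free conditions protect the α‑centre of the aldehyde.

**Step 9**
Reactants: 19 (the hexaene from step 8)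
Product: 20 1,4‑dimethoxy‑2‑methyl‑3‑[(3S,7S,11R)‑3,7,11‑trimethyl‑14‑[(1R,3S)‑3‑[(2R)‑6‑methylheptan‑2‑yl]cyclopentyl]tetradecyl]naphthalene
Conditions: H2 (50 bar), [Ir(cod)(L)][B(C6H3(CF3)2)4] (3 mol %, L = (R)‑2‑phenyl‑8‑(di‑o‑tolylphosphinooxy)‑5,6,7,8‑tetrahydroquinoline), CH2Cl2, rt
Reagents that add atoms: none
Why: Pfaltz‑type iridium N,P‑catalysed asymmetric hydrogenation of unfunctionalised trisubstituted olefins reads the face from the position of the vinylic hydrogen, so one catalyst antipode turns the three (E)‑chain olefins into C3(S), C7(S) and C11(R) and the (E)‑olefin next to the ring into the (2R)‑methyl centre, while the other two double bonds are simply saturated and the ring centres stay as set in step 1.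

**Step 10**
Reactants: 20 (the saturated dimethyl ether from step 9)
Product: 21 2‑methyl‑3‑[(3S,7S,11R)‑3,7,11‑trimethyl‑14‑[(1R,3S)‑3‑[(2R)‑6‑methylheptan‑2‑yl]cyclopentyl]tetradecyl]naphthalene‑1,4‑dione
Conditions: (NH4)2Ce(NO3)6, MeCN/H2O, 0 °C
Reagents that add atoms: water, O
Why: Oxidative demethylation of the 1,4‑dimethoxyarene by the cerium ammonium nitrate (water attacks the radical cation and methanol leaves) gives the quinone without touching the saturated chain or any stereocentre.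

**Compound list**
1 | cis‑cyclopentane‑1,3‑dicarboxylic anhydride, (1R,5S)‑3‑oxabicyclo[3.2.1]octane‑2,4‑dione (meso, achiral) | O=C1OC(=O)[C@@H]2CC[C@H]1C2 | starting material
2 | (1S,5R)‑4‑hydroxy‑3‑oxabicyclo[3.2.1]octan‑2‑one (hemiacylal, both C4 epimers, held as its catechol borate) | OC1[C@@H]2CC[C@H](C(=O)O1)C2 | intermediate
3 | (1S,3R)‑3‑(hydroxymethyl)cyclopentane‑1‑carboxylic acid | OC[C@@H]1CC[C@H](C(=O)O)C1 | intermediate
4 | (1S,5R)‑3‑oxabicyclo[3.2.1]octan‑2‑one | O=C1OC[C@@H]2CC[C@H]1C2 | intermediate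
5 | (1S,5R)‑3‑oxabicyclo[3.2.1]octan‑2‑ol (lactol, both anomers) | OC1OC[C@@H]2CC[C@H]1C2 | intermediate
6 | [(1R,3S)‑3‑ethynylcyclopentyl]methanol | OC[C@@H]1CC[C@H](C#C)C1 | intermediate
7 | 1‑chloro‑3‑methylbut‑2‑ene (prenyl chloride) | CC(C)=CCCl | starting material
8 | [(1E)‑2‑[(1S,3R)‑3‑[(dimethylalumanyloxy)methyl]cyclopentyl]prop‑1‑en‑1‑yl]dimethylalumane | C[Al](C)OC[C@@H]1CC[C@H](/C(C)=C/[Al](C)C)C1 | intermediate
9 | [(1R,3S)‑3‑[(2E)‑6‑methylhepta‑2,5‑dien‑2‑yl]cyclopentyl]methanol | OC[C@@H]1CC[C@H](/C(C)=C/CC=C(C)C)C1 | intermediate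
10 | (1R,3S)‑3‑[(2E)‑6‑methylhepta‑2,5‑dien‑2‑yl]cyclopentane‑1‑carbaldehyde | O=C[C@@H]1CC[C@H](/C(C)=C/CC=C(C)C)C1 | intermediate
11 | 2‑bromo‑1,4‑dimethoxy‑3‑methylnaphthalene | COc1c(Br)c(C)c(OC)c2ccccc12 | starting material
12 | (2E,6E)‑1‑bromo‑3,7,11‑trimethyldodeca‑2,6,10‑triene | CC(C)=CCC/C(C)=C/CC/C(C)=C/CBr | starting material
13 | (1,4‑dimethoxy‑3‑methylnaphthalen‑2‑yl)magnesium bromide | COc1c([Mg]Br)c(C)c(OC)c2ccccc12 | intermediate
14 | 1,4‑dimethoxy‑2‑methyl‑3‑[(2E,6E)‑3,7,11‑trimethyldodeca‑2,6,10‑trien‑1‑yl]naphthalene | COc1c(C)c(C/C=C(\C)CC/C=C(\C)CCC=C(C)C)c(OC)c2ccccc12 | intermediate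
15 | (2E,6E,10E)‑12‑(1,4‑dimethoxy‑3‑methylnaphthalen‑2‑yl)‑2,6,10‑trimethyldodeca‑2,6,10‑trien‑1‑ol | COc1c(C)c(C/C=C(\C)CC/C=C(\C)CC/C=C(\C)CO)c(OC)c2ccccc12 | intermediate
16 | 2‑[(2E,6E,10E)‑12‑bromo‑3,7,11‑trimethyldodeca‑2,6,10‑trien‑1‑yl]‑1,4‑dimethoxy‑3‑methylnaphthalene | COc1c(C)c(C/C=C(\C)CC/C=C(\C)CC/C=C(\C)CBr)c(OC)c2ccccc12 | intermediate
17 | [(3E,7E,11E)‑13‑(1,4‑dimethoxy‑3‑methylnaphthalen‑2‑yl)‑3,7,11‑trimethyltrideca‑3,7,11‑trien‑1‑yl]triphenylphosphonium bromide | COc1c(C)c(C/C=C(\C)CC/C=C(\C)CC/C=C(\C)CC[P+](c3ccccc3)(c3ccccc3)c3ccccc3)c(OC)c2ccccc12.[Br-] | intermediate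
18 | [(3E,7E,11E)‑13‑(1,4‑dimethoxy‑3‑methylnaphthalen‑2‑yl)‑3,7,11‑trimethyltrideca‑3,7,11‑trien‑1‑ylidene]triphenylphosphorane | COc1c(C)c(C/C=C(\C)CC/C=C(\C)CC/C=C(\C)CC=P(c3ccccc3)(c3ccccc3)c3ccccc3)c(OC)c2ccccc12 | intermediate
19 | 2‑[(2E,6E,10E,13Z)‑3,7,11‑trimethyl‑14‑[(1R,3S)‑3‑[(2E)‑6‑methylhepta‑2,5‑dien‑2‑yl]cyclopentyl]tetradeca‑2,6,10,13‑tetraen‑1‑yl]‑1,4‑dimethoxy‑3‑methylnaphthalene | COc1c(C)c(C/C=C(\C)CC/C=C(\C)CC/C=C(\C)C/C=C\[C@@H]3CC[C@H](/C(C)=C/CC=C(C)C)C3)c(OC)c2ccccc12 | intermediate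
20 | 1,4‑dimethoxy‑2‑methyl‑3‑[(3S,7S,11R)‑3,7,11‑trimethyl‑14‑[(1R,3S)‑3‑[(2R)‑6‑methylheptan‑2‑yl]cyclopentyl]tetradecyl]naphthalene | COc1c(C)c(CC[C@@H](C)CCC[C@@H](C)CCC[C@@H](C)CCC[C@@H]3CC[C@H]([C@H](C)CCCC(C)C)C3)c(OC)c2ccccc12 | intermediate
21 | 2‑methyl‑3‑[(3S,7S,11R)‑3,7,11‑trimethyl‑14‑[(1R,3S)‑3‑[(2R)‑6‑methylheptan‑2‑yl]cyclopentyl]tetradecyl]naphthalene‑1,4‑dione | CC1=C(CC[C@@H](C)CCC[C@@H](C)CCC[C@@H](C)CCC[C@@H]2CC[C@H]([C@H](C)CCCC(C)C)C2)C(=O)c2ccccc2C1=O | target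

**Totals**
Total step count: 10. Longest linear sequence: 7 (steps 1, 2, 3, 4, 8, 9, 10).

**Three steps most likely to fail**

Step 1 (the new desymmetrising reduction). The anhydride carbonyl may bind the oxazaborolidine too weakly, giving slow turnover or low ee. The fallback is known chemistry, sets out from 1 and returns at 4. Cinchona‑alkaloid‑catalysed methanolysis of 1 ((DHQD)2AQN, MeOH, Et2O, −30 °C) opens one enantiotopic carbonyl and gives (1R,3S)‑3‑(methoxycarbonyl)cyclopentane‑1‑carboxylic acid F1. BH3·SMe2 in THF reduces only the free acid to methyl (1S,3R)‑3‑(hydroxymethyl)cyclopentane‑1‑carboxylate F2. Catalytic TsOH in warm toluene then closes F2 to lactone 4.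

Step 8 (ylide alkylation and Wittig with two advanced fragments). The allylic bromide may eliminate or the aldehyde may epimerise. The fallback sets out from 10, uses 16, and returns at 19. Ohira–Bestmann homologation of 10 (K2CO3, MeOH) gives (1R,3S)‑1‑ethynyl‑3‑[(2E)‑6‑methylhepta‑2,5‑dien‑2‑yl]cyclopentane F3. Copper‑mediated coupling of F3 with 16 (CuI, NaI, K2CO3, DMF, rt) gives 2‑[(2E,6E,10E)‑3,7,11‑trimethyl‑14‑[(1R,3S)‑3‑[(2E)‑6‑methylhepta‑2,5‑dien‑2‑yl]cyclopentyl]tetradeca‑2,6,10‑trien‑13‑yn‑1‑yl]‑1,4‑dimethoxy‑3‑methylnaphthalene F4. Semi‑hydrogenation of F4 (H2 1 bar, Pd/CaCO3 poisoned with Pb(OAc)2, quinoline) gives 19.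

Step 9 (four centres in one hydrogenation). The olefin next to the ring may be mismatched with the neighbouring ring centre, and the skipped dienes or the allylic ring CH may suffer double‑bond migration before reduction. The fallback sets the ring‑adjacent methyl centre beforehand by iminium catalysis; it sets out from 6 and returns at 20.
- Carboalumination of 6 as in step 3, but trapping the alkenylalanate (nBuLi) with (CH2O)n, gives (2E)‑3‑[(1S,3R)‑3‑(hydroxymethyl)cyclopentyl]but‑2‑en‑1‑ol F5.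
- MnO2 oxidises only the allylic hydroxyl to (2E)‑3‑[(1S,3R)‑3‑(hydroxymethyl)cyclopentyl]but‑2‑enal F6.
- Transfer hydrogenation with (S)‑2‑tert‑butyl‑3‑methylimidazolidin‑4‑one trichloroacetate and Hantzsch ester (CHCl3, −30 °C; E/Z‑convergent, catalyst‑controlled) gives (3R)‑3‑[(1S,3R)‑3‑(hydroxymethyl)cyclopentyl]butanal F7.
- Wittig reaction with isobutylidenetriphenylphosphorane gives [(1R,3S)‑3‑[(2R,4Z)‑6‑methylhept‑4‑en‑2‑yl]cyclopentyl]methanol F8.
- Dess–Martin oxidation gives (1R,3S)‑3‑[(2R,4Z)‑6‑methylhept‑4‑en‑2‑yl]cyclopentane‑1‑carbaldehyde F9.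
- The step 8 procedure with 16 (through 17 and 18) gives 2‑[(2E,6E,10E,13Z)‑3,7,11‑trimethyl‑14‑[(1R,3S)‑3‑[(2R,4Z)‑6‑methylhept‑4‑en‑2‑yl]cyclopentyl]tetradeca‑2,6,10,13‑tetraen‑1‑yl]‑1,4‑dimethoxy‑3‑methylnaphthalene F10.
- Hydrogenation of F10 under the step 9 conditions, where only the three chain olefins are now stereogenic, gives 20.

**Further compounds**
F1 | step 1 | (1R,3S)‑3‑(methoxycarbonyl)cyclopentane‑1‑carboxylic acid | OC(=O)[C@@H]1CC[C@H](C(=O)OC)C1
F2 | step 1 | methyl (1S,3R)‑3‑(hydroxymethyl)cyclopentane‑1‑carboxylate | OC[C@@H]1CC[C@H](C(=O)OC)C1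
F3 | step 8 | (1R,3S)‑1‑ethynyl‑3‑[(2E)‑6‑methylhepta‑2,5‑dien‑2‑yl]cyclopentane | C#C[C@@H]1CC[C@H](/C(C)=C/CC=C(C)C)C1
F4 | step 8 | 2‑[(2E,6E,10E)‑3,7,11‑trimethyl‑14‑[(1R,3S)‑3‑[(2E)‑6‑methylhepta‑2,5‑dien‑2‑yl]cyclopentyl]tetradeca‑2,6,10‑trien‑13‑yn‑1‑yl]‑1,4‑dimethoxy‑3‑methylnaphthalene | COc1c(C)c(C/C=C(\C)CC/C=C(\C)CC/C=C(\C)CC#C[C@@H]3CC[C@H](/C(C)=C/CC=C(C)C)C3)c(OC)c2ccccc12
F5 | step 9 | (2E)‑3‑[(1S,3R)‑3‑(hydroxymethyl)cyclopentyl]but‑2‑en‑1‑ol | OC[C@@H]1CC[C@H](/C(C)=C/CO)C1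
F6 | step 9 | (2E)‑3‑[(1S,3R)‑3‑(hydroxymethyl)cyclopentyl]but‑2‑enal | OC[C@@H]1CC[C@H](/C(C)=C/C=O)C1
F7 | step 9 | (3R)‑3‑[(1S,3R)‑3‑(hydroxymethyl)cyclopentyl]butanal | OC[C@@H]1CC[C@H]([C@H](C)CC=O)C1
F8 | step 9 | [(1R,3S)‑3‑[(2R,4Z)‑6‑methylhept‑4‑en‑2‑yl]cyclopentyl]methanol | OC[C@@H]1CC[C@H]([C@H](C)C/C=C\C(C)C)C1
F9 | step 9 | (1R,3S)‑3‑[(2R,4Z)‑6‑methylhept‑4‑en‑2‑yl]cyclopentane‑1‑carbaldehyde | O=C[C@@H]1CC[C@H]([C@H](C)C/C=C\C(C)C)C1
F10 | step 9 | 2‑[(2E,6E,10E,13Z)‑3,7,11‑trimethyl‑14‑[(1R,3S)‑3‑[(2R,4Z)‑6‑methylhept‑4‑en‑2‑yl]cyclopentyl]tetradeca‑2,6,10,13‑tetraen‑1‑yl]‑1,4‑dimethoxy‑3‑methylnaphthalene | COc1c(C)c(C/C=C(\C)CC/C=C(\C)CC/C=C(\C)C/C=C\[C@@H]3CC[C@H]([C@H](C)C/C=C\C(C)C)C3)c(OC)c2ccccc12
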